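## Retrosynthetic overview
1. C2–C3: an acetate ketene silyl acetal adds axially to the cyclic peroxycarbenium ion from a 3-methoxy-1,2-dioxane. This sets C3 cis to the C4 ethyl group.
2. O1–C6 closes the only ring, in the penultimate step, by 6-endo cycloperoxymercuration of a Z-trisubstituted alkenyl hydroperoxy acetal. Alkene geometry together with C4 fixes the Et/alkyl peroxide carbon C6.
3. C4–C5 is the key bond. A Z-alkenylcopper (side-chain copper reagent plus but-1-yne, carbocupration) displaces triflate from methyl (S)-2-triflyloxybutanoate, a chiral enolonium equivalent, by SN2 with inversion.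
4. The side-chain iodide comes from butanal by SOMO α-allylation (C10), Schlosser–Wittig olefination (11E) and hydroboration–iodination.

Assumption: atoms are labelled in the plakortin manner (C1 ester carbonyl, O2 on C3, O1 on C6, C10 the side-chain stereocentre). The SMILES then reads 3S,4S,6S,10R,11E. The C3 side chain, the C4 ethyl and the C6 ethyl lie on one ring face, and the long chain lies on the other.

## Route

Step 1
Reactants: 1 butanal; 2 allyltrimethylsilane
Product: 3 (R)-2-ethylpent-4-enal
Conditions: (2S,5S)-5-benzyl-2-tert-butyl-3-methylimidazolidin-4-one·TFA (20 mol %), (NH4)2Ce(NO3)6 (2.5 equiv), NaHCO3, H2O (1 equiv), DME, −20 °C, 24 h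
Reagents that add atoms: none
Why: Organo-SOMO α-allylation, in which tetravalent cerium oxidises the E-enamine to a radical cation whose Re face is covered by the catalyst benzyl group, so the allylsilane adds to the Si face and, after a second oxidation and loss of silicon, gives the R centre (C10, typically about 90% ee).

Step 2
Reactants: 3 (R)-2-ethylpent-4-enal; 4 propyltriphenylphosphonium bromide
Product: 6 (4R,5E)-4-ethylocta-1,5-diene, via β-oxido ylide 5 (not isolated)
Conditions: 4, PhLi (1.0 equiv), THF–Et2O, 0 °C; 3, −78 °C; PhLi (1.0 equiv), −78 → −30 °C; MeOH, −30 °C → rt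
Reagents that add atoms: none
Why: Schlosser modification of the Wittig reaction, in which the lithiobetaine is deprotonated to the β-oxido ylide and reprotonated to the threo betaine, whose syn elimination gives the E alkene (>95:5), while C10 is safe because the aldehyde is consumed at −78 °C before the second base arrives.

Step 3
Reactants: 6 (4R,5E)-4-ethylocta-1,5-diene
Product: 8 (4R,5E)-4-ethyl-1-iodooct-5-ene, via B-alkyl-9-BBN 7 (not isolated)
Conditions: 9-BBN-H (1.05 equiv), THF, 0 °C → rt; then NaOMe/MeOH, I2, 0 °C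
Reagents that add atoms: iodine, II
Why: Hydroboration–iodination, in which 9-BBN-H adds anti-Markovnikov to the terminal alkene only and I2 cleaves the primary B–C bond of the methoxide ate complex, with no stereocentre touched.

Step 4
Reactants: 9 methyl (S)-2-hydroxybutanoate
Product: 10 methyl (S)-2-(trifluoromethylsulfonyloxy)butanoate
Conditions: Tf2O (1.1 equiv), 2,6-lutidine (1.2 equiv), CH2Cl2, −78 → −20 °C; cold silica plug, used at once
Reagents that add atoms: trifluoromethanesulfonic anhydride, O=S(=O)(OS(=O)(=O)C(F)(F)F)C(F)(F)F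
Why: O-sulfonylation leaves the C–O bond intact, so the S configuration is retained, and it makes the ester α-carbon a strong, configurationally defined electrophile.

Step 5 (key step)
Reactants: 8 (4R,5E)-4-ethyl-1-iodooct-5-ene; 10 methyl (S)-2-(trifluoromethylsulfonyloxy)butanoate; 11 but-1-yne
Product: 16 methyl (2S,3Z,8R,9E)-2,4,8-triethyldodeca-3,9-dienoate, via alkyllithium 12 (not isolated), via alkylmagnesium bromide 13 (not isolated), via alkylcopper 14 (not isolated), via Z-alkenylcopper 15 (not isolated)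
Conditions: 8, t-BuLi (2.0 equiv), pentane–Et2O 3:2, −78 °C; MgBr2·OEt2, −78 → 0 °C; CuBr·SMe2 (1.0 equiv), Et2O–SMe2, −45 °C; 11 (1.2 equiv), −25 °C, 3 h; DMPU, then 10 (1.1 equiv), −60 → −10 °C
Reagents that add atoms: none
Why: Proposed new method: polar Li–I exchange at −78 °C avoids the 5-hexenyl radical closure onto the chain alkene; Normant carbocupration then adds chain and copper syn across but-1-yne with the chain on the internal carbon, hence cis to Cu; the alkenylcopper, a geometry-defined stand-in for the α-carbon C5 of a C6 carbonyl, displaces triflate from 10, in which the normally nucleophilic ester α-carbon C4 acts as a chiral enolonium equivalent, by SN2 with inversion and retained alkene geometry, giving 2S and 3Z in one operation and creating the dissonant C3/C6 1,4-dioxygen pattern from two donor carbons; the closest known reaction types are carbocupration–alkylation of alkenylcoppers and the invertive substitution of α-hydroxy ester triflates and sulfonates by organocuprates or zinc-catalysed Grignard reagents.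

Step 6
Reactants: 16 methyl (2S,3Z,8R,9E)-2,4,8-triethyldodeca-3,9-dienoate
Product: 18 (2S,3Z,8R,9E)-2,4,8-triethyl-1-methoxydodeca-3,9-dien-1-yl acetate (C1 epimers), via aluminium hemiacetal 17 (not isolated)
Conditions: i-Bu2AlH (1.2 equiv), CH2Cl2, −78 °C; then pyridine, DMAP, Ac2O, −78 → −20 °C
Reagents that add atoms: acetic anhydride, CC(=O)OC(C)=O
Why: Rychnovsky reductive acetylation traps the tetrahedral aluminium hemiacetal before it collapses, so the epimerisable β,γ-unsaturated aldehyde is never free, C4 is preserved, and the new acetal carbon (C3) forms as an inconsequential epimer mixture.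

Step 7
Reactants: 18 (2S,3Z,8R,9E)-2,4,8-triethyl-1-methoxydodeca-3,9-dien-1-yl acetate
Product: 19 (2S,3Z,8R,9E)-2,4,8-triethyl-1-methoxydodeca-3,9-dien-1-yl hydroperoxide (C1 epimers)
Conditions: anhydrous H2O2 in Et2O (10 equiv), camphorsulfonic acid (5 mol %), 0 °C
Reagents that add atoms: hydrogen peroxide, OO
Why: Acid-catalysed perhydrolysis (SN1 acetal exchange), in which acetate leaves to give a methoxy-stabilised oxocarbenium ion that excess H2O2 captures faster than the product hydroperoxide can, under acid too weak to protonate the alkenes.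

Step 8
Reactants: 19 (2S,3Z,8R,9E)-2,4,8-triethyl-1-methoxydodeca-3,9-dien-1-yl hydroperoxide
Product: 21 (4S,6S)-4,6-diethyl-6-[(4R,5E)-4-ethyloct-5-en-1-yl]-3-methoxy-1,2-dioxane (C3 epimers), via organomercurial 20 (not isolated)
Conditions: Hg(OAc)2 (1.05 equiv), CH2Cl2, 0 °C → rt; then NaBH4, 2 M aq NaOH, 0 °C, under N2
Reagents that add atoms: none
Why: Cycloperoxymercuration–demercuration, in which divalent mercury activates the electron-rich trisubstituted alkene and the hydroperoxide oxygen opens the mercurinium ion anti at the tertiary carbon (Markovnikov, 6-endo) through a chair where A1,3 strain with the Z chain keeps C4–H in the alkene plane, so the substituent cis to C4 (the chain) becomes axial and trans to the equatorial C4 ethyl, which is 6S, before NaBH4 replaces the ring-bound mercury by hydrogen.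

Step 9
Reactants: 21 (4S,6S)-4,6-diethyl-6-[(4R,5E)-4-ethyloct-5-en-1-yl]-3-methoxy-1,2-dioxane; 22 1-(tert-butyldimethylsilyloxy)-1-methoxyethene
Product: 24 methyl 2-[(3S,4S,6S)-4,6-diethyl-6-[(4R,5E)-4-ethyloct-5-en-1-yl]-1,2-dioxan-3-yl]acetate, via peroxycarbenium triflate 23 (not isolated)
Conditions: 22 (2 equiv), Me3SiOTf (0.2 equiv), CH2Cl2, −78 °C
Reagents that add atoms: none
Why: Mukaiyama-type alkylation of a peroxycarbenium ion, in which the silyl triflate ionises the more basic exocyclic methoxy group, the half-chair cation is locked with the C4 ethyl pseudoequatorial (the flipped form would place it syn-axial to an alkyl group on quaternary C6), and the ketene silyl acetal attacks axially on the face opposite the axial C6 chain, giving the axial CH2CO2Me group cis to the C4 ethyl, which is 3S.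

## Compound list
1 | butanal | CCCC=O | starting material
2 | allyltrimethylsilane | C=CC[Si](C)(C)C | starting material
3 | (R)-2-ethylpent-4-enal | O=C[C@H](CC)CC=C | intermediate
4 | propyltriphenylphosphonium bromide | CCC[P+](c1ccccc1)(c1ccccc1)c1ccccc1.[Br-] | starting material
5 | lithium β-oxido ylide from 3 and the propylidene ylide (carbinol epimers) | [Li+].[O-]C([C@H](CC)CC=C)C(CC)=P(c1ccccc1)(c1ccccc1)c1ccccc1 | intermediate
6 | (4R,5E)-4-ethylocta-1,5-diene | CC/C=C/[C@H](CC)CC=C | intermediate
7 | 9-[(4R,5E)-4-ethyloct-5-en-1-yl]-9-borabicyclo[3.3.1]nonane | CC/C=C/[C@H](CC)CCCB1C2CCCC1CCC2 | intermediate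
8 | (4R,5E)-4-ethyl-1-iodooct-5-ene | CC/C=C/[C@H](CC)CCCI | intermediate
9 | methyl (S)-2-hydroxybutanoate | CC[C@H](O)C(=O)OC | starting material
10 | methyl (S)-2-(trifluoromethylsulfonyloxy)butanoate | CC[C@H](OS(=O)(=O)C(F)(F)F)C(=O)OC | intermediate
11 | but-1-yne | CCC#C | starting material
12 | [(4R,5E)-4-ethyloct-5-en-1-yl]lithium | CC/C=C/[C@H](CC)CCC[Li] | intermediate
13 | [(4R,5E)-4-ethyloct-5-en-1-yl]magnesium bromide | CC/C=C/[C@H](CC)CCC[Mg]Br | intermediate
14 | [(4R,5E)-4-ethyloct-5-en-1-yl]copper | CC/C=C/[C@H](CC)CCC[Cu] | intermediate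
15 | [(1Z,6R,7E)-2,6-diethyldeca-1,7-dien-1-yl]copper | CC/C=C/[C@H](CC)CCC/C(CC)=C\[Cu] | intermediate
16 | methyl (2S,3Z,8R,9E)-2,4,8-triethyldodeca-3,9-dienoate | CC/C=C/[C@H](CC)CCC/C(CC)=C\[C@H](CC)C(=O)OC | intermediate
17 | diisobutylaluminium hemiacetal of 16 (acetal epimers) | CC/C=C/[C@H](CC)CCC/C(CC)=C\[C@H](CC)C(OC)O[Al](CC(C)C)CC(C)C | intermediate
18 | (2S,3Z,8R,9E)-2,4,8-triethyl-1-methoxydodeca-3,9-dien-1-yl acetate (C1 epimers) | CC/C=C/[C@H](CC)CCC/C(CC)=C\[C@H](CC)C(OC)OC(C)=O | intermediate
19 | (2S,3Z,8R,9E)-2,4,8-triethyl-1-methoxydodeca-3,9-dien-1-yl hydroperoxide (C1 epimers) | CC/C=C/[C@H](CC)CCC/C(CC)=C\[C@H](CC)C(OC)OO | intermediate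
20 | 5-(acetoxymercurio) derivative of 21, Hg equatorial and anti to O1 (C3 epimers) | CC/C=C/[C@H](CC)CCC[C@@]1(CC)[C@@H]([Hg]OC(C)=O)[C@H](CC)C(OC)OO1 | intermediate
21 | (4S,6S)-4,6-diethyl-6-[(4R,5E)-4-ethyloct-5-en-1-yl]-3-methoxy-1,2-dioxane (C3 epimers) | CC/C=C/[C@H](CC)CCC[C@@]1(CC)C[C@H](CC)C(OC)OO1 | intermediate
22 | 1-(tert-butyldimethylsilyloxy)-1-methoxyethene | C=C(OC)O[Si](C)(C)C(C)(C)C | starting material
23 | cyclic peroxycarbenium triflate from 21 (C3=O2 cation) | CC/C=C/[C@H](CC)CCC[C@@]1(CC)C[C@H](CC)C=[O+]O1.[O-]S(=O)(=O)C(F)(F)F | intermediate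
24 | methyl 2-[(3S,4S,6S)-4,6-diethyl-6-[(4R,5E)-4-ethyloct-5-en-1-yl]-1,2-dioxan-3-yl]acetate | CC/C=C/[C@H](CC)CCC[C@@]1(CC)C[C@H](CC)[C@H](CC(=O)OC)OO1 | target

## Count and risks
Total steps: 9. Longest linear sequence: 8 (steps 1, 2, 3, 5, 6, 7, 8, 9). Step 4 is a one-step side branch. No protecting groups are used.

**Risk 1, step 5.**
- The alkenylcopper may be too sluggish towards a secondary triflate.
- Bromide or iodide in the pot may displace triflate first and erode the C4 configuration.
- Elimination to the crotonate may compete.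

The fallback sets out from 8 and comes back at 19. It swaps the polarity of the partners. Compound 8, but-1-yne 11 and B2pin2 react under CuCl/Xantphos/NaOtBu by syn-borylcupration followed by alkylation of the alkenylcopper with the primary iodide. This gives 2-[(1Z,6R,7E)-2,6-diethyldeca-1,7-dien-1-yl]-4,4,5,5-tetramethyl-1,3,2-dioxaborolane F1. Ipso-substitution of boron with MesI(OAc)2/BF3·OEt2 and exchange with NaOTf gives, with retention, the [(1Z,6R,7E)-2,6-diethyldeca-1,7-dien-1-yl](mesityl)iodonium triflate F2. Butanal 1 is then α-alkenylated by F2 under CuBr (10 mol %) and the imidazolidinone enantiomer that delivers 2S. Here the enamine meets a trivalent alkenylcopper species and the alkene geometry is kept. The product is (2S,3Z,8R,9E)-2,4,8-triethyldodeca-3,9-dienal F3, which is taken at once with H2O2, MeOH and camphorsulfonic acid to 19.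

**Risk 2, step 8.**
- 5-exo closure to a 1,2-dioxolane may compete.
- Mercuration of the chain alkene may compete.
- The A1,3 bias may be lower than expected.

The fallback sets out from 18 and comes back at 21. It makes the C6–O bond first and closes the ring at C3. Co(thd)2, O2 and Et3SiH in 1,2-dichloroethane hydroperoxysilylate the trisubstituted alkene at its tertiary carbon and leave the 1,2-disubstituted alkene alone. This gives the (2S,8R,9E)-2,4,8-triethyl-1-methoxy-4-(triethylsilylperoxy)dodec-9-en-1-yl acetate F4 as about a 1:1 mixture at C6. Catalytic Me3SiOTf then closes the silyl peroxide onto the oxocarbenium ion released from the acetoxy ether. The products are 21 and its 6-epimer, (4S,6R)-4,6-diethyl-6-[(4R,5E)-4-ethyloct-5-en-1-yl]-3-methoxy-1,2-dioxane F5, which is removed by chromatography. This costs half the material.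

**Risk 3, step 9.**
- Endocyclic C3–O2 ionisation may open the ring to a β-methoxy ester.
- The peroxide may fragment under the Lewis acid.
- Facial selectivity next to the C4 ethyl may be modest.

The fallback sets out from 21 and comes back at 24. It forms the C3–O2 bond last instead of C2–C3. Mild hydrolysis (AcOH–H2O–THF) gives (4S,6S)-4,6-diethyl-6-[(4R,5E)-4-ethyloct-5-en-1-yl]-1,2-dioxan-3-ol F6. Its open hydroperoxy-aldehyde form is trapped by Ph3P=CHCO2Me as methyl (2E,4S,6S,10R,11E)-4,6,10-triethyl-6-hydroperoxytetradeca-2,11-dienoate F7. Et2NH in CF3CH2OH closes F7 by 6-exo oxa-Michael addition to 24 and its 3-epimer, methyl 2-[(3R,4S,6S)-4,6-diethyl-6-[(4R,5E)-4-ethyloct-5-en-1-yl]-1,2-dioxan-3-yl]acetate F8. The 3,4-trans isomer F8 is expected to predominate. It must therefore be separated and recycled through base-induced retro-Michael opening to F7.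

## Further compounds
F1 | step 5 | 2-[(1Z,6R,7E)-2,6-diethyldeca-1,7-dien-1-yl]-4,4,5,5-tetramethyl-1,3,2-dioxaborolane | CC/C=C/[C@H](CC)CCC/C(CC)=C\B1OC(C)(C)C(C)(C)O1
F2 | step 5 | [(1Z,6R,7E)-2,6-diethyldeca-1,7-dien-1-yl](mesityl)iodonium triflate | CC/C=C/[C@H](CC)CCC/C(CC)=C\[I+]c1c(C)cc(C)cc1C.[O-]S(=O)(=O)C(F)(F)F
F3 | step 5 | (2S,3Z,8R,9E)-2,4,8-triethyldodeca-3,9-dienal | CC/C=C/[C@H](CC)CCC/C(CC)=C\[C@H](CC)C=O
F4 | step 8 | (2S,8R,9E)-2,4,8-triethyl-1-methoxy-4-(triethylsilylperoxy)dodec-9-en-1-yl acetate (C1 and C4 epimers) | CC/C=C/[C@H](CC)CCCC(CC)(OO[Si](CC)(CC)CC)C[C@H](CC)C(OC)OC(C)=O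
F5 | step 8 | (4S,6R)-4,6-diethyl-6-[(4R,5E)-4-ethyloct-5-en-1-yl]-3-methoxy-1,2-dioxane | CC/C=C/[C@H](CC)CCC[C@]1(CC)C[C@H](CC)C(OC)OO1
F6 | step 9 | (4S,6S)-4,6-diethyl-6-[(4R,5E)-4-ethyloct-5-en-1-yl]-1,2-dioxan-3-ol | CC/C=C/[C@H](CC)CCC[C@@]1(CC)C[C@H](CC)C(O)OO1
F7 | step 9 | methyl (2E,4S,6S,10R,11E)-4,6,10-triethyl-6-hydroperoxytetradeca-2,11-dienoate | CC/C=C/[C@H](CC)CCC[C@](CC)(OO)C[C@H](CC)/C=C/C(=O)OC
F8 | step 9 | methyl 2-[(3R,4S,6S)-4,6-diethyl-6-[(4R,5E)-4-ethyloct-5-en-1-yl]-1,2-dioxan-3-yl]acetate | CC/C=C/[C@H](CC)CCC[C@@]1(CC)C[C@H](CC)[C@@H](CC(=O)OC)OO1
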